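**Retrosynthetic overview**

1. Ring B (the C=N ring) is opened last. The N–C-3 and C-1–C-8a bonds go back to acetonitrile and a biaryl (R)-carbinol; forward, the nitrile displaces an in situ triflate with inversion and the nitrilium ion closes onto the arene (interrupted Ritter reaction ending in a Bischler–Napieralski-type closure).
2. Enabling feature: in ring A (the benzo ring of the isoquinoline) the methoxy groups at C-6 and C-8 are para and ortho to C-8a, the carbon that must attack the nitrilium carbon, but meta to C-4a, which carries the C-4–C-3 chain, and C-5 is blocked by the naphthyl ring. C-8a is therefore the only free ortho position and a strongly nucleophilic one, while bridging of the aryl ring to C-3 (phenonium ion) gets no help.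
3. The biaryl bond C-5–C-1' is cut to a bromo carbinol (from 1-bromo-3,5-dimethoxybenzene, (R)-propylene oxide and NBS) and a naphthyl boronate (Suzuki–Miyaura coupling).
4. The substituted naphthalene ring is made by Dötz benzannulation of a 2-methoxyphenyl Fischer carbene with propyne, which places OH (the coupling handle), CH3 and both OCH3 groups without regiochemical ambiguity.
5. Order of ring formation: ring A is bought, the second naphthalene ring is made in step 4, the biaryl is joined in step 7, ring B is closed in step 8.

Key step: step 8

Remark (assumption): the target SMILES fixes only C-3 (S configuration) and leaves the biaryl axis open; the route sets C-3 and carries the axis as the mixture of atropo-diastereomers that the biaryl coupling gives.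

**Route**

Step 1
Reactants: 1 1-bromo-3,5-dimethoxybenzene; 2 (R)-2-methyloxirane
Product: 5 (R)-1-(3,5-dimethoxyphenyl)propan-2-ol, via 3,5-dimethoxyphenylmagnesium bromide 3 (not isolated), via bromomagnesium alkoxide 4 (not isolated)
Conditions: Mg, THF, 23–40 °C; then CuI (10 mol%), 2, −30 → 0 °C; 1 M HCl
Reagents that add atoms: none
Why: Copper-catalysed opening of a terminal epoxide by an aryl Grignard reagent takes place at the unsubstituted carbon, so the stereocenter of 2 is carried over untouched as the (R)-carbinol.

Step 2
Reactants: 5 (R)-1-(3,5-dimethoxyphenyl)propan-2-ol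
Product: 6 (R)-1-(2-bromo-3,5-dimethoxyphenyl)propan-2-ol
Conditions: NBS (1.0 equiv), MeCN, −10 → 0 °C, dark
Reagents that add atoms: N-bromosuccinimide, O=C1CCC(=O)N1Br
Why: Electrophilic aromatic bromination should go to the position para to one methoxy group and ortho to the other (the two such positions are equivalent) in preference to the more hindered position between the methoxy groups, as is usual for 5-alkylresorcinol dimethyl ethers.

Step 3
Reactants: 7 2-bromoanisole; 8 chromium hexacarbonyl Cr(CO)6
Product: 11 pentacarbonyl[methoxy(2-methoxyphenyl)methylidene]chromium, via 2-methoxyphenyllithium 9 (not isolated), via lithium acylchromate 10 (not isolated)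
Conditions: n-BuLi, Et2O, −78 → 0 °C; Cr(CO)6, Et2O, 0 → 23 °C; then Me3OBF4, CH2Cl2, 0 °C
Reagents that add atoms: trimethyloxonium tetrafluoroborate, C[O+](C)C.F[B-](F)(F)F
Why: Fischer carbene synthesis, in which bromine–lithium exchange gives the aryllithium, this adds to a CO ligand of Cr(CO)6, and the acyl chromate is O-methylated by the Meerwein salt.

Step 4
Reactants: 11 pentacarbonyl[methoxy(2-methoxyphenyl)methylidene]chromium; 12 propyne
Product: 14 4,5-dimethoxy-2-methylnaphthalen-1-ol, via tricarbonylchromium naphthol complex 13 (not isolated)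
Conditions: propyne (1 M in THF, 2 equiv), THF, 50 °C, sealed tube; then air, Et2O, 23 °C, 30 min; chromatography under argon, used at once
Reagents that add atoms: none
Why: Dötz benzannulation, in which the alkyne inserts with its unsubstituted carbon bonded to the carbene carbon, and CO insertion and electrocyclic closure onto the free ortho carbon of the anisyl ring should give the 4-methoxy-1-naphthol with the methyl group next to the new hydroxyl (the usual regiochemistry of terminal alkynes) and the anisyl methoxy group peri to the carbene-derived one; air removes the Cr(CO)3 fragment.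

Step 5
Reactants: 14 4,5-dimethoxy-2-methylnaphthalen-1-ol
Product: 15 4,5-dimethoxy-2-methylnaphthalen-1-yl trifluoromethanesulfonate
Conditions: Tf2O, pyridine, CH2Cl2, −20 → 0 °C, argon
Reagents that add atoms: triflic anhydride, O=S(=O)(OS(=O)(=O)C(F)(F)F)C(F)(F)F
Why: O-Triflation of a phenol turns the hydroxyl made by the benzannulation into a cross-coupling handle at the carbon that must carry the biaryl bond, and removes the air sensitivity of the naphthol.

Step 6
Reactants: 15 4,5-dimethoxy-2-methylnaphthalen-1-yl trifluoromethanesulfonate
Product: 16 2-(4,5-dimethoxy-2-methylnaphthalen-1-yl)-4,4,5,5-tetramethyl-1,3,2-dioxaborolane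
Conditions: pinacolborane (3 equiv), Et3N (4 equiv), PdCl2(dppf) (5 mol%), dioxane, 100 °C
Reagents that add atoms: pinacolborane, CC1(C)OBOC1(C)C
Why: Palladium-catalysed Miyaura-type borylation of an aryl triflate with pinacolborane and Et3N, a variant that tolerates ortho substituents and electron-rich rings.

Step 7
Reactants: 6 (R)-1-(2-bromo-3,5-dimethoxyphenyl)propan-2-ol; 16 2-(4,5-dimethoxy-2-methylnaphthalen-1-yl)-4,4,5,5-tetramethyl-1,3,2-dioxaborolane
Product: 17 (R)-1-[2-(4,5-dimethoxy-2-methylnaphthalen-1-yl)-3,5-dimethoxyphenyl]propan-2-ol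
Conditions: Pd(OAc)2 (5 mol%), SPhos (10 mol%), K3PO4 (3 equiv), toluene/H2O (10:1), 100 °C
Reagents that add atoms: none
Why: Suzuki–Miyaura coupling with a bulky, electron-rich dialkylbiarylphosphine, the ligand class that delivers tetra-ortho-substituted biaryls; the carbinol stereocenter is not involved, and the product is expected as a mixture of two atropo-diastereomers that are carried on together.

Step 8
Reactants: 17 (R)-1-[2-(4,5-dimethoxy-2-methylnaphthalen-1-yl)-3,5-dimethoxyphenyl]propan-2-ol; 18 acetonitrile
Product: 22 (3S)-5-(4,5-dimethoxy-2-methylnaphthalen-1-yl)-6,8-dimethoxy-1,3-dimethyl-3,4-dihydroisoquinoline (O-methylancistrocladinine), via secondary triflate 19 (not isolated), via N-alkylnitrilium triflate 20 (not isolated), via dihydroisoquinolinium triflate 21 (not isolated)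
Conditions: CH2Cl2/MeCN (1:1, dry), 2,6-di-tert-butyl-4-methylpyridine (2.5 equiv), Tf2O (1.2 equiv, dropwise), −40 → 23 °C; then 1 M NaOH
Reagents that add atoms: none
Why: Proposed new method: Tf2O turns the (R)-carbinol into the secondary triflate 19, acetonitrile (in large excess) displaces triflate from the rear in an SN2 step to give the (S)-N-alkylnitrilium ion 20, and the free ortho carbon of the dimethoxyphenyl ring (the later C-8a) attacks the nitrilium carbon and loses a proton to give the cyclic iminium salt 21, which base sets free. The closest known reaction types are the Ritter reaction, the Tf2O-promoted annulation of 2-arylethanols with nitriles to 3,4-dihydroisoquinolines, and the ring closure of nitrilium ions in the Bischler–Napieralski reaction; new is the use of an enantioenriched secondary carbinol with the demand for clean inversion. The one ring that closes (ring B) is formed by a 6-endo-dig Friedel–Crafts (Houben–Hoesch-type) attack on the nitrilium carbon. The single stereocenter C-3 is controlled by the epoxide-derived carbinol carbon, whose configuration is inverted from R to S in the displacement. The step needs displacement by the nitrile to outrun aryl participation (a phenonium ion would give retention or a 4-methyl isomer), ionization and elimination, and it needs ring closure at one position only. Both follow from the substitution pattern, since the two methoxy groups are meta to the carbon that carries the side chain and so do not stabilize a phenonium ion, but are ortho and para to the attacking carbon, and the other ortho position is blocked by the naphthyl group; the hindered weak base and low temperature hold back elimination, and the product stays N-protonated so that it is not alkylated.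

**Compound list**

1 | 1-bromo-3,5-dimethoxybenzene | COc1cc(Br)cc(OC)c1 | starting material
2 | (R)-2-methyloxirane ((R)-propylene oxide) | C[C@@H]1CO1 | starting material
3 | 3,5-dimethoxyphenylmagnesium bromide (not isolated) | COc1cc(OC)cc([Mg]Br)c1 | intermediate
4 | bromomagnesium (R)-1-(3,5-dimethoxyphenyl)propan-2-olate (not isolated) | C[C@@H](O[Mg]Br)Cc1cc(OC)cc(OC)c1 | intermediate
5 | (R)-1-(3,5-dimethoxyphenyl)propan-2-ol | C[C@@H](O)Cc1cc(OC)cc(OC)c1 | intermediate
6 | (R)-1-(2-bromo-3,5-dimethoxyphenyl)propan-2-ol | C[C@@H](O)Cc1cc(OC)cc(OC)c1Br | intermediate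
7 | 2-bromoanisole | COc1ccccc1Br | starting material
8 | chromium hexacarbonyl Cr(CO)6 | O=C=[Cr](=C=O)(=C=O)(=C=O)(=C=O)=C=O | starting material
9 | 2-methoxyphenyllithium (not isolated) | COc1ccccc1[Li] | intermediate
10 | lithium pentacarbonyl[(2-methoxyphenyl)(oxido)methylidene]chromate (not isolated) | [Li+].COc1ccccc1C([O-])=[Cr](=C=O)(=C=O)(=C=O)(=C=O)=C=O | intermediate
11 | pentacarbonyl[methoxy(2-methoxyphenyl)methylidene]chromium | COC(c1ccccc1OC)=[Cr](=C=O)(=C=O)(=C=O)(=C=O)=C=O | intermediate
12 | propyne | CC#C | starting material
13 | tricarbonyl(4,5-dimethoxy-2-methylnaphthalen-1-ol)chromium, Cr(CO)3 bound to the face of the phenol ring and written as a separate part in the SMILES (not isolated) | COc1cc(C)c(O)c2cccc(OC)c12.O=C=[Cr](=C=O)=C=O | intermediate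
14 | 4,5-dimethoxy-2-methylnaphthalen-1-ol | COc1cc(C)c(O)c2cccc(OC)c12 | intermediate
15 | 4,5-dimethoxy-2-methylnaphthalen-1-yl trifluoromethanesulfonate | COc1cc(C)c(OS(=O)(=O)C(F)(F)F)c2cccc(OC)c12 | intermediate
16 | 2-(4,5-dimethoxy-2-methylnaphthalen-1-yl)-4,4,5,5-tetramethyl-1,3,2-dioxaborolane | COc1cc(C)c(B3OC(C)(C)C(C)(C)O3)c2cccc(OC)c12 | intermediate
17 | (R)-1-[2-(4,5-dimethoxy-2-methylnaphthalen-1-yl)-3,5-dimethoxyphenyl]propan-2-ol (axis undefined) | C[C@@H](O)Cc1cc(OC)cc(OC)c1-c1c(C)cc(OC)c2c(OC)cccc12 | intermediate
18 | acetonitrile | CC#N | starting material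
19 | (R)-1-[2-(4,5-dimethoxy-2-methylnaphthalen-1-yl)-3,5-dimethoxyphenyl]propan-2-yl trifluoromethanesulfonate (not isolated) | C[C@@H](OS(=O)(=O)C(F)(F)F)Cc1cc(OC)cc(OC)c1-c1c(C)cc(OC)c2c(OC)cccc12 | intermediate
20 | N-[(S)-1-[2-(4,5-dimethoxy-2-methylnaphthalen-1-yl)-3,5-dimethoxyphenyl]propan-2-yl]acetonitrilium triflate (not isolated) | C[C@H]([N+]#CC)Cc1cc(OC)cc(OC)c1-c1c(C)cc(OC)c2c(OC)cccc12.[O-]S(=O)(=O)C(F)(F)F | intermediate
21 | (3S)-5-(4,5-dimethoxy-2-methylnaphthalen-1-yl)-6,8-dimethoxy-1,3-dimethyl-3,4-dihydroisoquinolin-2-ium triflate (not isolated) | COc1cc(OC)c(-c2c(C)cc(OC)c3c(OC)cccc23)c2c1C(C)=[NH+][C@@H](C)C2.[O-]S(=O)(=O)C(F)(F)F | intermediate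
22 | (3S)-5-(4,5-dimethoxy-2-methylnaphthalen-1-yl)-6,8-dimethoxy-1,3-dimethyl-3,4-dihydroisoquinoline (O-methylancistrocladinine) | COc1cc(OC)c(-c2c(C)cc(OC)c3c(OC)cccc23)c2c1C(C)=N[C@@H](C)C2 | target

**Step count and risks**

Total step count: 8. Longest linear sequence: 6 steps (steps 3, 4, 5, 6, 7 and 8, from 2-bromoanisole); steps 1 and 2 form the second branch, which joins at step 7.

The three steps most likely to fail:

1. Step 8 (Proposed new method). What may go wrong: loss of configurational purity at C-3 if aryl participation or ionization competes with direct displacement by the nitrile, and loss of material by elimination toward the conjugated propenyl arene. The fallback uses known chemistry only, sets out from 17 and comes back at 22. Mitsunobu azidation of 17 (PPh3, DIAD, diphenylphosphoryl azide, THF, 0 → 23 °C) should give with inversion the (S)-azide F1. Staudinger reduction (PPh3, THF/H2O, 50 °C) should give the (S)-amine F2. Acetylation (Ac2O, Et3N, CH2Cl2) should give the (S)-acetamide F3. Bischler–Napieralski cyclodehydration (Tf2O, 2-chloropyridine, CH2Cl2, −78 → 23 °C, then 1 M NaOH) should then close ring B to 22.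

2. Step 7. What may go wrong: protodeboronation of the hindered boronate while transmetalation onto the hindered arylpalladium species is slow, and interception of that species by the neighbouring free hydroxyl (C–O closure or hydride transfer). The fallback changes to a Negishi coupling with the naphthalene as the electrophile; it sets out from 6 and 15 and comes back at 17. Silylation of 6 (TBSCl, imidazole, DMF) should give the silyl ether F4. Bromine–lithium exchange (n-BuLi, THF, −78 °C) and transmetalation with ZnCl2 should give the arylzinc chloride F5, used in solution. Coupling with triflate 15 (Pd2(dba)3, RuPhos, THF/NMP, 70 °C) should give the silylated biaryl F6. Bu4NF in THF should then free the carbinol 17.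

3. Step 6. What may go wrong: slow oxidative addition into the hindered, electron-rich C–O bond and reduction of the triflate to the arene by a palladium hydride. The fallback reverses the polarity of the coupling and needs no naphthyl boronate; it sets out from 6 (and uses 15) and comes back at 17. Treating 6 with NaH (THF, 0 °C), then n-BuLi (−78 °C), then B(OiPr)3 and 1 M HCl should give the cyclic boronic hemiester F7, in which the side-chain oxygen is tied to boron. Suzuki–Miyaura coupling of F7 with triflate 15 (Pd(OAc)2, SPhos, K3PO4, toluene/H2O, 100 °C) should give 17 directly, the B–O bond being cleaved in the coupling.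

Further compounds
F1 | step 8 | 1-[2-[(2S)-2-azidopropyl]-4,6-dimethoxyphenyl]-4,5-dimethoxy-2-methylnaphthalene | C[C@H](N=[N+]=[N-])Cc1cc(OC)cc(OC)c1-c1c(C)cc(OC)c2c(OC)cccc12
F2 | step 8 | (2S)-1-[2-(4,5-dimethoxy-2-methylnaphthalen-1-yl)-3,5-dimethoxyphenyl]propan-2-amine | C[C@H](N)Cc1cc(OC)cc(OC)c1-c1c(C)cc(OC)c2c(OC)cccc12
F3 | step 8 | N-[(2S)-1-[2-(4,5-dimethoxy-2-methylnaphthalen-1-yl)-3,5-dimethoxyphenyl]propan-2-yl]acetamide | C[C@H](NC(C)=O)Cc1cc(OC)cc(OC)c1-c1c(C)cc(OC)c2c(OC)cccc12
F4 | step 7 | [(2R)-1-(2-bromo-3,5-dimethoxyphenyl)propan-2-yl]oxy-tert-butyldimethylsilane | C[C@@H](O[Si](C)(C)C(C)(C)C)Cc1cc(OC)cc(OC)c1Br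
F5 | step 7 | [2-[(2R)-2-(tert-butyldimethylsilyloxy)propyl]-4,6-dimethoxyphenyl]zinc chloride | C[C@@H](O[Si](C)(C)C(C)(C)C)Cc1cc(OC)cc(OC)c1[Zn]Cl
F6 | step 7 | tert-butyl-[(2R)-1-[2-(4,5-dimethoxy-2-methylnaphthalen-1-yl)-3,5-dimethoxyphenyl]propan-2-yl]oxy-dimethylsilane | C[C@@H](O[Si](C)(C)C(C)(C)C)Cc1cc(OC)cc(OC)c1-c1c(C)cc(OC)c2c(OC)cccc12
F7 | step 6 | (3R)-6,8-dimethoxy-3-methyl-3,4-dihydro-1H-benzo[c][1,2]oxaborinin-1-ol | C[C@@H]1Cc2cc(OC)cc(OC)c2B(O)O1
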